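## Retrosynthetic overview

1. Target 10 comes from stilbene 9 by one hydrogenation (three C=C, two O-benzyl groups); 9 comes from two molecules of aldehyde 8 by McMurry coupling.
2. The (S) benzylic quaternary carbon of 8 comes from an aromatic Claisen rearrangement of aryl cyclopentenyl ether 6, which relays an allylic C–O stereocentre into the aryl–C bond.
3. The key bond is the allylic C–O bond of 6, made enantioselectively by adding the O–H of phenol 5 across achiral diene 4.
4. Diene 4 comes from 2,2-dimethylcyclopentanone 1 (dehydrogenation, MeLi, dehydration).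
5. Ring order: no ring is built; the cyclopentane is bought in 1 and both benzene rings in 5.

Assumption: 1 and 5 are taken as catalogue starting materials, and the ligand enantiomer named in step 3 is assumed to give the (S) ether (its antipode is used if the first run shows the (R) ether).

## Route

Step 1
Reactants: 1 2,2-dimethylcyclopentan-1-one
Product: 2 5,5-dimethylcyclopent-2-en-1-one
Conditions: IBX (2 equiv), PhF/DMSO (2:1), 75 °C
Reagents that add atoms: none
Why: IBX α,β-dehydrogenation of a ketone works here because 1 can enolise only toward its single CH2–C=O side, so only one enone can form and no stereocentre is involved.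

Step 2
Reactants: 2 5,5-dimethylcyclopent-2-en-1-one
Product: 4 1,5,5-trimethylcyclopenta-1,3-diene, via allylic alcohol 3 (not isolated)
Conditions: MeLi (1.2 equiv), Et2O, −78 → 0 °C; H2O, separate; then p-TsOH·H2O (2 mol%), pentane, 0 °C → rt; distil
Reagents that add atoms: methyllithium, [Li]C
Why: 1,2-addition of MeLi to the non-enolisable enone gives tertiary allylic alcohol 3, and acid-catalysed E1 dehydration through the allyl cation gives the conjugated endocyclic diene 4 (any exocyclic isomer feeds the same allylpalladium species in step 3); no stereocentre is formed.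

Step 3
Reactants: 4 1,5,5-trimethylcyclopenta-1,3-diene; 5 3-(benzyloxy)-4-hydroxybenzaldehyde
Product: 6 3-(benzyloxy)-4-{[(1S)-3,4,4-trimethylcyclopent-2-en-1-yl]oxy}benzaldehyde
Conditions: Pd2(dba)3·CHCl3 (2.5 mol%), (R,R)-DACH-phenyl Trost ligand (7.5 mol%), 4 (1.5 equiv), toluene, 0 °C; stop at full conversion of 5, filter through silica
Reagents that add atoms: none
Why: Proposed new method: an enantioselective palladium-hydride hydroaryloxylation of a 5,5-disubstituted cyclopentadiene, in which ArO–H protonates the zerovalent-palladium–diene complex at the unsubstituted terminus C4 to give a 1-methyl-η3-cyclopentenyl palladium phenoxide, the two face-isomeric allyl complexes interconvert by reversible β-hydride elimination back to the achiral diene, and the phenoxide attacks the only accessible allyl terminus (C3, remote from CMe2) inside the chiral pocket of the ligand, setting the (1S) C–O stereocentre; the closest known reaction types are the racemic palladium-catalysed addition of phenols to cyclic 1,3-dienes, the palladium-catalysed enantioselective hydroamination of cyclohexadiene and the Tsuji–Trost asymmetric allylic etherification of cyclic allyl carbonates with phenols.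

Step 4
Reactants: 6 3-(benzyloxy)-4-{[(1S)-3,4,4-trimethylcyclopent-2-en-1-yl]oxy}benzaldehyde
Product: 8 3-(benzyloxy)-4-hydroxy-5-[(1S)-1,5,5-trimethylcyclopent-2-en-1-yl]benzaldehyde, via ortho-dienone 7 (not isolated)
Conditions: Eu(fod)3 (10 mol%), PhCl, 110 °C, sealed tube; recrystallise 8 (heptane/EtOAc) to ≥99% ee
Reagents that add atoms: none
Why: In this aromatic Claisen ([3,3]-sigmatropic) rearrangement the only free ortho carbon (the other carries OBn, the para carbon CHO) bonds to the methyl-bearing allyl terminus on the ring face the oxygen leaves, so the (1S) C–O centre of 6 is relayed suprafacially into the (S) quaternary carbon, and dienone 7 tautomerises to phenol 8.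

Step 5
Reactants: 8 3-(benzyloxy)-4-hydroxy-5-[(1S)-1,5,5-trimethylcyclopent-2-en-1-yl]benzaldehyde (two molecules)
Product: 9 4,4'-[(E)-ethene-1,2-diyl]bis{2-(benzyloxy)-6-[(1S)-1,5,5-trimethylcyclopent-2-en-1-yl]phenol}
Conditions: TiCl4 (4 equiv), Zn (8 equiv), pyridine, THF, reflux (reagent pre-formed before 8 is added)
Reagents that add atoms: none
Why: McMurry reductive carbonyl homocoupling on low-valent titanium joins the two aldehyde carbons; excess reagent covers the free phenol, the cyclopentene and benzyl ether are inert, the E/Z ratio is irrelevant, and 8 of ≥99% ee gives ≤1% of the meso diastereomer.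

Step 6
Reactants: 9 4,4'-[(E)-ethene-1,2-diyl]bis{2-(benzyloxy)-6-[(1S)-1,5,5-trimethylcyclopent-2-en-1-yl]phenol}
Product: 10 5,5'-(ethane-1,2-diyl)bis{3-[(1S)-1,2,2-trimethylcyclopentyl]benzene-1,2-diol}
Conditions: H2 (4 bar), 10% Pd/C, EtOAc/EtOH (1:1), rt; filter and concentrate under argon
Reagents that add atoms: none
Why: Heterogeneous catalytic hydrogenation with concurrent benzyl-ether hydrogenolysis saturates the stilbene and both cis-disubstituted cyclopentene double bonds and frees both catechols in one operation; the quaternary stereocentres carry no hydrogen and cannot epimerise.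

## Compound list

1 | 2,2-dimethylcyclopentan-1-one | CC1(C)CCCC1=O | starting material
2 | 5,5-dimethylcyclopent-2-en-1-one | CC1(C)CC=CC1=O | intermediate
3 | 1,5,5-trimethylcyclopent-2-en-1-ol (racemic, not isolated) | CC1(O)C=CCC1(C)C | intermediate
4 | 1,5,5-trimethylcyclopenta-1,3-diene | CC1=CC=CC1(C)C | intermediate
5 | 3-(benzyloxy)-4-hydroxybenzaldehyde | O=Cc1ccc(O)c(OCc2ccccc2)c1 | starting material
6 | 3-(benzyloxy)-4-{[(1S)-3,4,4-trimethylcyclopent-2-en-1-yl]oxy}benzaldehyde | O=Cc1ccc(O[C@@H]2C=C(C)C(C)(C)C2)c(OCc3ccccc3)c1 | intermediate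
7 | 5-(benzyloxy)-4-oxo-3-[(1R)-1,5,5-trimethylcyclopent-2-en-1-yl]cyclohexa-1,5-diene-1-carbaldehyde (not isolated; ring C3 undefined; the CIP label is R only because the ring carbon now ranks below CMe2, the spatial arrangement is that of 8) | O=CC1=CC(C(=O)C(OCc2ccccc2)=C1)[C@@]3(C)C=CCC3(C)C | intermediate
8 | 3-(benzyloxy)-4-hydroxy-5-[(1S)-1,5,5-trimethylcyclopent-2-en-1-yl]benzaldehyde | O=Cc1cc(OCc2ccccc2)c(O)c([C@@]3(C)C=CCC3(C)C)c1 | intermediate
9 | 4,4'-[(E)-ethene-1,2-diyl]bis{2-(benzyloxy)-6-[(1S)-1,5,5-trimethylcyclopent-2-en-1-yl]phenol} | Oc1c(OCc2ccccc2)cc(/C=C/c2cc(OCc3ccccc3)c(O)c([C@@]3(C)C=CCC3(C)C)c2)cc1[C@@]1(C)C=CCC1(C)C | intermediate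
10 | 5,5'-(ethane-1,2-diyl)bis{3-[(1S)-1,2,2-trimethylcyclopentyl]benzene-1,2-diol} (CNP0144189.1) | CC1(C)CCC[C@]1(C)c1cc(CCc2cc(O)c(O)c([C@@]3(C)CCCC3(C)C)c2)cc(O)c1O | target

## Step count and risks

Total step count: 6. Longest linear sequence: 6 steps (1 → 2 → 4 → 6 → 8 → 9 → 10); 5 enters at step 3.

**Step 3 (proposed new reaction).** Phenol addition to dienes is reversible, so the ee of 6 can erode with time, and C-alkylation or the wrong hydropalladation regiochemistry may compete. The fallback uses known chemistry, sets out from 2 and comes back at 6. MeLi is added to 2 as in step 2, but alcohol 3 is isolated. Oxidative 1,3-transposition with pyridinium chlorochromate (C5H5NH[CrO3Cl]) in CH2Cl2 gives 3,4,4-trimethylcyclopent-2-en-1-one F1. Reduction with (S)-Me-CBS oxazaborolidine and catecholborane in toluene at −78 °C gives (1R)-3,4,4-trimethylcyclopent-2-en-1-ol F2; the (R) sense follows the usual model with the alkenyl arm as the large group and is checked by Mosher analysis. Mitsunobu etherification of F2 with 5 (PPh3, DIAD, THF, 0 °C) proceeds with inversion and gives 6.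

**Step 4 (Claisen rearrangement).** The new aryl–C bond is made at a fully substituted carbon next to CMe2, and 6 can instead eliminate back to 4 and 5. The fallback makes the quaternary centre by methyl addition instead; it sets out from 2 and comes back at 10.
- 3-Bromo-4,5-dimethoxybenzaldehyde F3 (bought) is converted with ethylene glycol and p-TsOH into 2-(3-bromo-4,5-dimethoxyphenyl)-1,3-dioxolane F4.
- Br/Li exchange (n-BuLi, THF, −78 °C) and 1,2-addition to 2 give racemic 1-[5-(1,3-dioxolan-2-yl)-2,3-dimethoxyphenyl]-5,5-dimethylcyclopent-2-en-1-ol F5.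
- Pyridinium chlorochromate with NaOAc in CH2Cl2 transposes it to 3-[5-(1,3-dioxolan-2-yl)-2,3-dimethoxyphenyl]-4,4-dimethylcyclopent-2-en-1-one F6.
- Copper-catalysed asymmetric conjugate addition of Me3Al (CuTC, monovalent copper thiophene-2-carboxylate, 5 mol%; chiral phosphoramidite chosen for the (S) product; Et2O, −30 °C) gives (3S)-3-[5-(1,3-dioxolan-2-yl)-2,3-dimethoxyphenyl]-3,4,4-trimethylcyclopentan-1-one F7.
- Wolff–Kishner reduction (N2H4·H2O, KOH, diethylene glycol, 200 °C) gives 2-{3,4-dimethoxy-5-[(1S)-1,2,2-trimethylcyclopentyl]phenyl}-1,3-dioxolane F8.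
- Aqueous HCl in THF gives 3,4-dimethoxy-5-[(1S)-1,2,2-trimethylcyclopentyl]benzaldehyde F9.
- McMurry coupling (TiCl4, Zn, THF) gives (E)-1,2-bis{3,4-dimethoxy-5-[(1S)-1,2,2-trimethylcyclopentyl]phenyl}ethene F10.
- H2 over Pd/C gives 1,2-bis{3,4-dimethoxy-5-[(1S)-1,2,2-trimethylcyclopentyl]phenyl}ethane F11.
- BBr3 in CH2Cl2 (−78 → 0 °C) gives 10.

**Step 5 (McMurry coupling).** The substrate is a hindered free phenol, and the Lewis-acidic titanium could add the phenol across the neighbouring cyclopentene. The fallback uses olefin metathesis instead; it sets out from 8 and comes back at 9. Wittig methylenation (Ph3PCH3Br, KOtBu, 2.5 equiv, THF) gives 2-(benzyloxy)-4-ethenyl-6-[(1S)-1,5,5-trimethylcyclopent-2-en-1-yl]phenol F12. Self-metathesis of F12 with second-generation Grubbs catalyst (CH2Cl2, 40 °C, ethylene swept out) gives 9; the hindered cyclopentene is not expected to take part.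

## Further compounds

F1 | step 3 | 3,4,4-trimethylcyclopent-2-en-1-one | O=C1C=C(C)C(C)(C)C1
F2 | step 3 | (1R)-3,4,4-trimethylcyclopent-2-en-1-ol | O[C@H]1C=C(C)C(C)(C)C1
F3 | step 4 | 3-bromo-4,5-dimethoxybenzaldehyde (bought, not made) | COc1cc(C=O)cc(Br)c1OC
F4 | step 4 | 2-(3-bromo-4,5-dimethoxyphenyl)-1,3-dioxolane | COc1cc(C2OCCO2)cc(Br)c1OC
F5 | step 4 | 1-[5-(1,3-dioxolan-2-yl)-2,3-dimethoxyphenyl]-5,5-dimethylcyclopent-2-en-1-ol (racemic) | COc1cc(C2OCCO2)cc(C3(O)C=CCC3(C)C)c1OC
F6 | step 4 | 3-[5-(1,3-dioxolan-2-yl)-2,3-dimethoxyphenyl]-4,4-dimethylcyclopent-2-en-1-one | COc1cc(C2OCCO2)cc(C3=CC(=O)CC3(C)C)c1OC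
F7 | step 4 | (3S)-3-[5-(1,3-dioxolan-2-yl)-2,3-dimethoxyphenyl]-3,4,4-trimethylcyclopentan-1-one | COc1cc(C2OCCO2)cc([C@@]3(C)CC(=O)CC3(C)C)c1OC
F8 | step 4 | 2-{3,4-dimethoxy-5-[(1S)-1,2,2-trimethylcyclopentyl]phenyl}-1,3-dioxolane | COc1cc(C2OCCO2)cc([C@@]3(C)CCCC3(C)C)c1OC
F9 | step 4 | 3,4-dimethoxy-5-[(1S)-1,2,2-trimethylcyclopentyl]benzaldehyde | COc1cc(C=O)cc([C@@]2(C)CCCC2(C)C)c1OC
F10 | step 4 | (E)-1,2-bis{3,4-dimethoxy-5-[(1S)-1,2,2-trimethylcyclopentyl]phenyl}ethene | COc1cc(/C=C/c2cc(OC)c(OC)c([C@@]3(C)CCCC3(C)C)c2)cc([C@@]2(C)CCCC2(C)C)c1OC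
F11 | step 4 | 1,2-bis{3,4-dimethoxy-5-[(1S)-1,2,2-trimethylcyclopentyl]phenyl}ethane | COc1cc(CCc2cc(OC)c(OC)c([C@@]3(C)CCCC3(C)C)c2)cc([C@@]2(C)CCCC2(C)C)c1OC
F12 | step 5 | 2-(benzyloxy)-4-ethenyl-6-[(1S)-1,5,5-trimethylcyclopent-2-en-1-yl]phenol | C=Cc1cc(OCc2ccccc2)c(O)c([C@@]3(C)C=CCC3(C)C)c1
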